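Compound numbers are fixed first: 1–34 in order of appearance in the steps, with 24 → 25 as the key step and 34 as the target. TBS = tert-butyldimethylsilyl, TES = triethylsilyl. Working atom numbers: seven-membered ring C10–C1–C2–C3–C4–C5–C9 (C10 carries the methylene, C4 the two methyls); five-membered ring C5–C6–C7–C8–C9 (C8 carries a methyl and C14); C14 carries C15 (CH2OAc) and C13; the lactone ring is C13–C12–C11(=O)–O–C16.

## The problem

Target 34 is a cis-fused hydroazulene whose cycloheptane bears an exocyclic methylene at C10 and a gem-dimethyl group at C4, and whose quaternary C8 bears a methyl group and the methine C14; C14 in turn carries the acetoxymethyl carbon C15 and C13 of a γ-butyrolactone. Five stereocentres are needed, three contiguous in the bicycle (5R, 8R, 9S) and two contiguous in the chain (14R, 13R). C5 can relay to C9 through the ring fusion and, through a temporary stereocentre at C7, to C8; C14 and C13 cannot be controlled from the ring, because the C8–C14 bond rotates freely, so they are best set on a cyclic template of their own. The C8–C14 bond joins a quaternary carbon to a doubly branched methine and is out of reach of fragment coupling or enolate alkylation; it has to form intramolecularly. The exocyclic alkene (lost to acid, ozone, hydrogenation or RuO4), the primary acetate and the lactone (lost to hydride and strong base) and C9 once C10 is a ketone (epimerisable) mean that methylenation must come last and under non-basic conditions. The enabling feature is the array C10–C9–C8(–C14)–C7: C9 is bonded both to C10 and to quaternary C8, and C8 has the ring methylene C7 as neighbour. A C8=C9 alkene can therefore attack a C10 aldehyde through C9, and the C8 cation can be quenched by a 1,2-shift of C14 from a C7 carbinol; this builds the seven-membered ring, the ring fusion, the quaternary centre and the C8–C14 bond together, at the price of a C7 ketone to be removed.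

## Retrosynthesis

**Methylene and lactone last.** The C10=CH2 bond of 34 is cut to the C10 ketone of keto lactone 33, and the lactone C11(=O)–O bond is traced through hydroxy lactone 32 to the C11/C16 1,4-diol of triol 30. Carrying the lactone or the alkene earlier would expose them to hydride, fluoride and radical steps; as alcohols or silyl ethers these positions are inert. The forward reaction must oxidise the unbranched C11 hydroxyl in preference to the β-branched C16 hydroxyl.

**C7 methylene from the C7 ketone.** Triol 30 comes from silyl ether 29, whose C7 methylene is traced through thionocarbonate 28 and alcohol 27 to the ketone of 26 and 25. A neopentyl ketone beside a quaternary centre resists hydrazone or thioketal chemistry, whereas radical deoxygenation is indifferent to hindrance. The C10 hydroxyl of 25 is parked as the TES ether 26 so that only C7 is deoxygenated.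

**Key cut: C9–C10 and C8–C14.** Hydroxy ketone 25 is opened to the monocyclic aldehyde 24, a cyclopentene with a tertiary allylic alcohol at C7 that carries C14. Against cuts that close the five-membered ring or the seven-membered ring alone, this one removes a ring, two skeletal bonds and two stereocentres (C8, C9). It also turns the congested C8–C14 bond into a C7–C14 bond that a carbonyl addition can make. The forward reaction must close a seven-membered ring on the tether face of C9 and migrate C14, not ring carbon C6.

**Side-chain adjustment.** Aldehyde 24 comes from dimethyl acetal 23, the C15 acetate from alcohol 22, the C11 silyl ether from triol 21, and 21 from the δ-lactone 20 by reduction. Reduction is required because C14 must not sit next to a carbonyl group when it migrates. The C15 oxygen is acylated, not silylated, so that it cannot capture the C8 cation.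

**Aldol cut: C7–C14.** Lactone 20 is divided into enone 11 and δ-lactone 19. With C14 as the α-carbon of a six-membered lactone, the enolate has fixed geometry and reacts anti to the C13 substituent, so C14 is set relative to C13 by the ring. An open-chain ester enolate would offer no such bias, since the two arms on C13 differ only as CH2O and CH2CH2. The precursors carry one stereocentre each; the forward reaction must add 1,2 to the enone, anti to the C5 substituent.

**Enone 11.** The C8=C9 bond is cut by ring-closing metathesis to dienone 10, the C7–C8 bond by alkenyllithium addition to amide 9, and the C5–C6 bond by an Eschenmoser–Claisen rearrangement of allylic alcohol 7. C5 bears a tertiary alkyl group, so conjugate addition of a tertiary nucleophile to a cyclopentenone is unattractive; a sigmatropic shift tolerates the bulk and transfers chirality from a carbinol made by catalytic reduction of enone 6.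

**Acyclic start.** Enone 6 comes from aldehyde 5 by olefination, 5 from nitrile 3 by partial reduction, and 3 from isobutyronitrile 1 and bromo acetal 2. One alkylation installs the C4 quaternary carbon and the whole C3–C2–C1–C10 chain, with C10 masked as a dimethyl acetal.

**Lactone 19.** The lactone is traced to hemiester 17 (acid-selective reduction), 17 to the prochiral anhydride 16 (enantioselective methanolysis, which sets C13), 16 to diacid 15, and 15 to silyl ether 13 of cyclopent-3-en-1-ylmethanol 12 by oxidative cleavage. Symmetry makes the fragment cheap, and a single catalytic step breaks it.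

## Roads not taken

**Alternative 1:** hydroformylation to bring in the lactone carbonyl carbon. The cut is the C11–C12 bond plus the lactol C–O bond. A rhodium hydride (from Rh(acac)(CO)2 and a chiral bisphosphite under CO/H2) would add across the C12=C13 methylidene of allylic alcohol A1, placing hydrogen on C13 and the formyl carbon on C12; the C16 hydroxyl would close to lactol A2, which on oxidation meets keto lactone 33.
- Merits: C11 arrives at the right oxidation level with no protecting groups, and the regiochemistry is the normal one for a 1,1-disubstituted alkene.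
- Weak points: such alkenes are the slowest hydroformylation substrates. C13 would have to be set by face selection on an alkene whose only nearby stereocentre is C14, itself beside a quaternary carbon; ligand control in that setting is not established. The cut also leaves the hydroazulene and the C8–C14 bond unsolved, so A1 would still need a core-forming step of the present kind.
- Comparison: for the lactone alone this road is shorter; the chosen plan spends steps 14, 15, 23 and 24 on redox and protection at C11 and C16. Against that, the chosen plan fixes C13 in a simple fragment by a catalyst-controlled desymmetrisation and fixes C14 relative to it on a ring, before valuable material is committed.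

**Alternative 2:** vinylcarbenoid cyclopropanation and Cope rearrangement. The cut is C1–C2 and C4–C5. A dirhodium tetracarboxylate such as Rh2(OAc)4 would decompose diazo ester A4; the carbenoid would cyclopropanate the vinyl group of vinylcyclopentene A3, and the cis-divinylcyclopropane would rearrange to cycloheptadiene ester A5.
- Merits: convergent; the seven-membered ring and the C4 quaternary carbon form in one operation with the finished side chain on board; no oxygen is left at C7.
- Weak points: the carbenoid terminus carries two methyl groups, so one must point inward in the boat transition state of the Cope step, which raises its barrier sharply. C9 remains sp2 in A5, so the ring fusion still has to be set by a face-selective reduction next to quaternary C8. The C2 ester must be excised and C10 still needs its carbon. A3 already contains the C8–C14 bond, so the hardest bond is moved into the fragment synthesis, not solved.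
- Comparison: this road is better in convergence and in redox economy at C7. The chosen plan sets against it that C9 and C8 are both fixed in the ring-forming event and that C10 emerges oxygenated, ready for methylenation.

**Alternative 3:** hydrogen-atom-transfer radical cyclisation. The cut is C8–C9. Fe(acac)3 and PhSiH3 would transfer a hydrogen atom to the 1,1-disubstituted alkene of cycloheptene ester A6; the tertiary C8 radical would add 5-exo to C9 of the unsaturated ester to give the tert-butyl ester A7.
- Merits: mild and tolerant of lactone and acetate; radical addition is well suited to a congested quaternary centre; cis fusion is the normal outcome of such a closure; C7 needs no deoxygenation; the ester carbon can become the methylene carbon by reduction and elimination.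
- Weak points: the C8 radical must distinguish its methyl group from the C14 chain in the transition state, with only the exocyclic C14 stereocentre to guide it, so the C8 configuration is uncertain. A6 needs a separate synthesis of the 4,4-dimethylcycloheptene with its C5 stereocentre. Reducing the tert-butyl ester of A7 beside an acetate and a lactone forces a protecting-group detour.
- Comparison: this road is as good or better in convergence and avoids the three-step removal of the C7 ketone. The chosen plan sets against it a stereospecific origin for C8 (a suprafacial shift from a defined C7 carbinol) and closure of the seven-membered ring in the same step.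

Key step: step 18

## Route

Assumption: the hydroquinine-derived catalyst (DHQ)2AQN is taken to open anhydride 16 to the (R)-hemiester 17; if it gave the enantiomer, the hydroquinidine-derived (DHQD)2AQN would be used instead.

Step 1
Reactants: 1 isobutyronitrile; 2 4-bromo-1,1-dimethoxybutane
Product: 3 6,6-dimethoxy-2,2-dimethylhexanenitrile
Conditions: LiN(iPr)2, THF, −78 °C; then 2, −78 °C to rt
Reagents that add atoms: none
Why: Alkylation of a tertiary nitrile anion with a primary bromide builds the C4 quaternary carbon and the whole C3–C10 chain in one step; the dimethyl acetal is inert to base.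

Step 2
Reactants: 3
Product: 5 6,6-dimethoxy-2,2-dimethylhexanal, via N-aluminated aldimine 4 (not isolated)
Conditions: iBu2AlH, CH2Cl2, −78 °C; then aqueous potassium sodium tartrate and wet silica gel (pH about 5), 0 °C
Reagents that add atoms: water, O
Why: Partial reduction of a nitrile by iBu2AlH stops at the aluminated imine, which has no α-hydrogen and cannot over-reduce; buffered hydrolysis frees the aldehyde while the acetal survives.

Step 3
Reactants: 5
Product: 6 (E)-9,9-dimethoxy-5,5-dimethylnon-3-en-2-one
Conditions: dimethyl (2-oxopropyl)phosphonate, NaH, THF, 0 °C to rt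
Reagents that add atoms: dimethyl (2-oxopropyl)phosphonate, CC(=O)CP(=O)(OC)OC
Why: Horner–Wadsworth–Emmons olefination of a non-enolisable aldehyde with a stabilised β-ketophosphonate; the tertiary substituent enforces the (E)-enone.

Step 4
Reactants: 6
Product: 7 (R,E)-9,9-dimethoxy-5,5-dimethylnon-3-en-2-ol
Conditions: (S)-1-methyl-3,3-diphenyltetrahydro-1H,3H-pyrrolo[1,2-c][1,3,2]oxazaborole ((S)-Me-CBS, 0.2 equiv), BH3·SMe2, toluene, −40 °C; MeOH quench
Reagents that add atoms: none
Why: Corey–Bakshi–Shibata reduction of a methyl alkenyl ketone; the alkenyl group acts as the large substituent, so the (S)-catalyst should deliver hydride to the face that gives the (R)-carbinol, with 1,2-reduction favoured over conjugate reduction.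

Step 5
Reactants: 7
Product: 9 (R,E)-3-(6,6-dimethoxy-2-methylhexan-2-yl)-N,N-dimethylhex-4-enamide, via ketene N,O-acetal 8 (not isolated)
Conditions: 1,1-dimethoxy-N,N-dimethylethanamine (5 equiv), xylenes, 140 °C
Reagents that add atoms: 1,1-dimethoxy-N,N-dimethylethanamine, CC(OC)(OC)N(C)C
Why: Eschenmoser–Claisen rearrangement under neutral conditions; in the chair transition state the carbinol methyl and the tertiary alkyl group are both pseudo-equatorial, so the (R)-carbinol is transferred suprafacially to (R)-configured C5 and the new alkene is (E).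

Step 6
Reactants: 9
Product: 10 (R,E)-5-(6,6-dimethoxy-2-methylhexan-2-yl)-2-methylocta-1,6-dien-3-one
Conditions: 2-bromopropene, tBuLi (2 equiv), Et2O, −78 °C; then 9, THF, −78 to 0 °C; pH 7 phosphate buffer
Reagents that add atoms: 2-bromopropene, CC(Br)=C
Why: Addition of an alkenyllithium to an N,N-dimethylamide gives a tetrahedral lithium hemiaminal that collapses to the ketone only on work-up, so over-addition is avoided; the buffered quench keeps the liberated amine from adding to the enone.

Step 7
Reactants: 10
Product: 11 (R)-4-(6,6-dimethoxy-2-methylhexan-2-yl)-2-methylcyclopent-2-en-1-one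
Conditions: second-generation Grubbs catalyst RuCl2(=CHPh)(PCy3)(H2IMes) (5 mol%), CH2Cl2, 40 °C
Reagents that add atoms: none
Why: Ring-closing metathesis of a 1,6-dienone to a 2-methylcyclopentenone with loss of propene, a well-known closure for this catalyst; the neutral conditions leave the γ-stereocentre C5 untouched.

Step 8
Reactants: 12 cyclopent-3-en-1-ylmethanol
Product: 13 tert-butyl(cyclopent-3-en-1-ylmethoxy)dimethylsilane
Conditions: tBuMe2SiCl, imidazole, CH2Cl2, rt
Reagents that add atoms: tert-butyldimethylsilyl chloride, CC(C)(C)[Si](C)(C)Cl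
Why: Standard silylation of a primary alcohol; this oxygen becomes the C16 oxygen and stays protected until step 23.

Step 9
Reactants: 13
Product: 15 3-(TBSO-methyl)pentanedioic acid, via dialdehyde 14 (not isolated)
Conditions: O3, CH2Cl2/MeOH, −78 °C; PPh3; then NaClO2, NaH2PO4, 2-methylbut-2-ene, tBuOH/H2O, rt
Reagents that add atoms: ozone, [O-][O+]=O; sodium chlorite, [Na+].[O-]Cl=O
Why: Ozonolysis of the symmetric cyclopentene followed by Pinnick oxidation of the crude dialdehyde gives the achiral 3-substituted glutaric acid; the weakly acidic buffer leaves the silyl ether in place.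

Step 10
Reactants: 15
Product: 16 4-(TBSO-methyl)oxane-2,6-dione
Conditions: Ac2O, 70 °C; evaporation
Reagents that add atoms: none
Why: Dehydration of a glutaric acid to its six-membered cyclic anhydride with acetic anhydride is routine for 3-substituted glutaric acids.

Step 11
Reactants: 16
Product: 17 (R)-3-(TBSO-methyl)-5-methoxy-5-oxopentanoic acid
Conditions: MeOH (10 equiv), hydroquinine anthraquinone-1,4-diyl diether ((DHQ)2AQN, 0.2 equiv), Et2O, −40 °C
Reagents that add atoms: methanol, CO
Why: Cinchona-alkaloid-catalysed enantioselective methanolysis (desymmetrisation) of a prochiral glutaric anhydride; the catalyst directs methanol to one of the two enantiotopic carbonyl groups and thereby sets C13.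

Step 12
Reactants: 17
Product: 19 (R)-4-(TBSO-methyl)oxan-2-one, via hydroxy ester 18 (not isolated)
Conditions: BH3·SMe2, THF, 0 °C to rt; MeOH quench; then pyridinium p-toluenesulfonate (cat.), toluene, 60 °C
Reagents that add atoms: none
Why: Borane reduces the carboxylic acid much faster than the methyl ester, and the δ-hydroxy ester lactonises under mild acid catalysis; the stereocentre is not involved.

Step 13
Reactants: 11; 19
Product: 20 (3R,4R)-4-(TBSO-methyl)-3-[(1R,4R)-4-(6,6-dimethoxy-2-methylhexan-2-yl)-1-hydroxy-2-methylcyclopent-2-en-1-yl]oxan-2-one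
Conditions: 19 (1.3 equiv), LiN(iPr)2, THF, −78 °C; then 11, −78 °C; AcOH quench at −78 °C
Reagents that add atoms: none
Why: Aldol addition of a lactone lithium enolate to the enone carbonyl (kinetic 1,2-addition at low temperature, conjugate addition being disfavoured by the tertiary alkyl group next to C9). The enolate reacts on its face anti to the C13 silyloxymethyl group (3,4-trans, sets C14) and the ketone is attacked anti to the C5 substituent (sets C7).

Step 14
Reactants: 20
Product: 21 (2S,3R)-3-(TBSO-methyl)-2-[(1R,4R)-4-(6,6-dimethoxy-2-methylhexan-2-yl)-1-hydroxy-2-methylcyclopent-2-en-1-yl]pentane-1,5-diol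
Conditions: LiAlH4, THF, 0 °C; aqueous potassium sodium tartrate
Reagents that add atoms: none
Why: Hydride reduction of the lactone to the diol should outpace retro-aldol cleavage of the aluminium alkoxide at 0 °C; it removes the carbonyl next to C14 so that C14 can migrate later.

Step 15
Reactants: 21
Product: 22 (2S,3R)-5-(TBSO)-3-(TBSO-methyl)-2-[(1R,4R)-4-(6,6-dimethoxy-2-methylhexan-2-yl)-1-hydroxy-2-methylcyclopent-2-en-1-yl]pentan-1-ol
Conditions: tBuMe2SiCl (1.05 equiv), imidazole, CH2Cl2, −20 to 0 °C
Reagents that add atoms: tert-butyldimethylsilyl chloride, CC(C)(C)[Si](C)(C)Cl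
Why: Sterically selective monosilylation; the C11 hydroxyl ends an unbranched CH2CH2 arm, whereas the C15 hydroxyl is flanked by the C14 methine and the fully substituted C7, and the tertiary hydroxyl is inert.

Step 16
Reactants: 22
Product: 23 (2S,3R)-5-(TBSO)-3-(TBSO-methyl)-2-[(1R,4R)-4-(6,6-dimethoxy-2-methylhexan-2-yl)-1-hydroxy-2-methylcyclopent-2-en-1-yl]pentyl acetate
Conditions: Ac2O, pyridine, 4-(dimethylamino)pyridine (cat.), CH2Cl2, 0 °C
Reagents that add atoms: acetic anhydride, CC(=O)OC(C)=O
Why: Acetylation of the remaining primary hydroxyl installs the acetate of the target; the tertiary allylic hydroxyl does not acylate under these conditions, and the ester lowers the nucleophilicity of the C15 oxygen for the key step.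

Step 17
Reactants: 23
Product: 24 (2S,3R)-5-(TBSO)-3-(TBSO-methyl)-2-[(1R,4R)-1-hydroxy-2-methyl-4-(2-methyl-6-oxohexan-2-yl)cyclopent-2-en-1-yl]pentyl acetate
Conditions: pyridinium p-toluenesulfonate (cat.), acetone/H2O (10:1), rt
Reagents that add atoms: water, O
Why: Mild hydrolysis of an aliphatic dimethyl acetal, which at this acidity should be faster than ionisation of the tertiary allylic alcohol or cleavage of the primary silyl ethers.

Step 18
Reactants: 24
Product: 25 (2R,3R)-5-(TBSO)-3-(TBSO-methyl)-2-[(1S,3aR,8R,8aR)-8-hydroxy-1,4,4-trimethyl-2-oxodecahydroazulen-1-yl]pentyl acetate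
Conditions: Me2AlCl (3 equiv), CH2Cl2, −78 to −40 °C; aqueous potassium sodium tartrate
Reagents that add atoms: none
Why: Me2AlCl converts the C7 hydroxyl into an aluminium alkoxide and activates the aldehyde, whereupon the C8=C9 alkene attacks C10 through its less substituted carbon C9 and the tertiary C8 cation is quenched by a 1,2-shift of C14 from C7 as C7 becomes the ketone. The closest known reaction type is the Prins-initiated semipinacol (Prins–pinacol) rearrangement of tertiary allylic alcohols and their silyl ethers. The seven-membered ring closes in the 7-exo-trig mode with respect to the aldehyde, with the C8=C9 bond outside the new ring, and the gem-dimethyl group at C4 helps the chain fold. C9 is controlled by the tether: the chain hangs from C5 on one face of the cyclopentene and can reach C9 only on that face, which gives the cis ring fusion. C8 is controlled by the C7 carbinol set in step 13: C14 lies on the face opposite the tether and shifts suprafacially with retention, anti to the incoming C10, so the C8 methyl ends cis to C10. C10 forms as a carbinol of either configuration (one is drawn) and is levelled by oxidation in step 25. The step needs C14 and not ring carbon C6 to migrate and needs the shift to outrun proton loss from the C8 methyl group; C6 migration would contract the ring to a strained cyclobutane, and the alkoxide donor with its anti-periplanar C7–C14 bond makes the shift the fastest exit. The C15 oxygen is acylated so that it cannot capture the C8 cation as a five-membered oxonium ion.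

Step 19
Reactants: 25
Product: 26 (2R,3R)-5-(TBSO)-3-(TBSO-methyl)-2-[(1S,3aR,8R,8aR)-1,4,4-trimethyl-2-oxo-8-(TESO)decahydroazulen-1-yl]pentyl acetate
Conditions: Et3SiOTf, 2,6-lutidine, CH2Cl2, −78 °C
Reagents that add atoms: triethylsilyl trifluoromethanesulfonate, CC[Si](CC)(CC)OS(=O)(=O)C(F)(F)F
Why: Silylation of the hindered secondary C10 hydroxyl with a silyl triflate; at −78 °C with a hindered pyridine base the C7 ketone should not be converted into a silyl enol ether.

Step 20
Reactants: 26
Product: 27 (2R,3R)-5-(TBSO)-3-(TBSO-methyl)-2-[(1S,2R,3aR,8R,8aR)-2-hydroxy-1,4,4-trimethyl-8-(TESO)decahydroazulen-1-yl]pentyl acetate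
Conditions: NaBH4, MeOH/THF (1:1), 0 °C
Reagents that add atoms: none
Why: Borohydride reduction of the cyclopentanone leaves the acetate and silyl ethers intact. The C7 epimer from hydride attack anti to the C8 side chain is drawn; either epimer serves, because C7 becomes a methylene group in step 22.

Step 21
Reactants: 27
Product: 28 (2R,3R)-5-(TBSO)-3-(TBSO-methyl)-2-[(1S,2R,3aR,8R,8aR)-1,4,4-trimethyl-2-[(phenoxycarbonothioyl)oxy]-8-(TESO)decahydroazulen-1-yl]pentyl acetate
Conditions: PhOC(S)Cl, 4-(dimethylamino)pyridine (3 equiv), MeCN, 50 °C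
Reagents that add atoms: O-phenyl chlorothionoformate, S=C(Cl)Oc1ccccc1
Why: Thionocarbonate formation through the acylpyridinium salt, which is reactive enough for a neopentyl secondary alcohol and avoids the strong base of xanthate formation that would endanger the acetate.

Step 22
Reactants: 28
Product: 29 (2R,3R)-5-(TBSO)-3-(TBSO-methyl)-2-[(1S,3aR,8R,8aR)-1,4,4-trimethyl-8-(TESO)decahydroazulen-1-yl]pentyl acetate
Conditions: Bu3SnH, AIBN (2,2′-azobis(2-methylpropionitrile), cat.), toluene, 100 °C
Reagents that add atoms: none
Why: Barton–McCombie deoxygenation; the radical chain is insensitive to the hindrance around C7, and no alkene is present at this stage to intercept the C7 radical.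

Step 23
Reactants: 29
Product: 30 (2R,3R)-5-hydroxy-2-[(1S,3aR,8R,8aR)-8-hydroxy-1,4,4-trimethyldecahydroazulen-1-yl]-3-(hydroxymethyl)pentyl acetate
Conditions: HF·pyridine, pyridine, THF, 0 °C to rt
Reagents that add atoms: none
Why: Fluoride-mediated cleavage of the secondary triethylsilyl ether and both primary tert-butyldimethylsilyl ethers under buffered conditions that leave the acetate untouched.

Step 24
Reactants: 30
Product: 32 (2R)-2-[(1S,3aR,8R,8aR)-8-hydroxy-1,4,4-trimethyldecahydroazulen-1-yl]-2-[(3R)-5-oxooxolan-3-yl]ethyl acetate, via lactol 31 (not isolated)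
Conditions: TEMPO (2,2,6,6-tetramethylpiperidin-1-oxyl, 0.2 equiv), PhI(OAc)2 (2.5 equiv), CH2Cl2, rt
Reagents that add atoms: none
Why: Oxoammonium-mediated oxidative lactonisation of a 1,4-diol; the unbranched C11 hydroxyl is oxidised first, the aldehyde is captured by the C16 hydroxyl as a five-membered lactol and this is oxidised to the lactone. The hindered secondary C10 hydroxyl should react much more slowly.

Step 25
Reactants: 32
Product: 33 (2R)-2-[(3R)-5-oxooxolan-3-yl]-2-[(1S,3aR,8aR)-1,4,4-trimethyl-8-oxodecahydroazulen-1-yl]ethyl acetate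
Conditions: Dess–Martin periodinane, NaHCO3, CH2Cl2, rt
Reagents that add atoms: none
Why: Dess–Martin oxidation of the secondary alcohol, at which both C10 epimers converge; the buffered, non-basic conditions should not epimerise C9.

Step 26
Reactants: 33
Product: 34 (2R)-2-[(3R)-5-oxooxolan-3-yl]-2-[(1R,3aR,8aS)-1,4,4-trimethyl-8-methylidenedecahydroazulen-1-yl]ethyl acetate
Conditions: Zn, CH2Br2, TiCl4, THF/CH2Cl2, 0 °C to rt
Reagents that add atoms: dibromomethane, BrCBr
Why: Lombardo methylenation; the zinc–titanium methylene reagent is non-basic, so C9 next to the ketone is not epimerised, and it converts ketones much faster than the lactone or the acetate.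

## Compound list

1 | isobutyronitrile | CC(C)C#N | starting material
2 | 4-bromo-1,1-dimethoxybutane | COC(OC)CCCBr | starting material
3 | 6,6-dimethoxy-2,2-dimethylhexanenitrile | COC(OC)CCCC(C)(C)C#N | intermediate
4 | N-(diisobutylalumanyl)-6,6-dimethoxy-2,2-dimethylhexan-1-imine | COC(OC)CCCC(C)(C)C=N[Al](CC(C)C)CC(C)C | intermediate
5 | 6,6-dimethoxy-2,2-dimethylhexanal | COC(OC)CCCC(C)(C)C=O | intermediate
6 | (E)-9,9-dimethoxy-5,5-dimethylnon-3-en-2-one | COC(OC)CCCC(C)(C)/C=C/C(C)=O | intermediate
7 | (R,E)-9,9-dimethoxy-5,5-dimethylnon-3-en-2-ol | COC(OC)CCCC(C)(C)/C=C/[C@@H](C)O | intermediate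
8 | (R,E)-1-[(9,9-dimethoxy-5,5-dimethylnon-3-en-2-yl)oxy]-N,N-dimethylethen-1-amine | COC(OC)CCCC(C)(C)/C=C/[C@@H](C)OC(=C)N(C)C | intermediate
9 | (R,E)-3-(6,6-dimethoxy-2-methylhexan-2-yl)-N,N-dimethylhex-4-enamide | COC(OC)CCCC(C)(C)[C@@H](/C=C/C)CC(=O)N(C)C | intermediate
10 | (R,E)-5-(6,6-dimethoxy-2-methylhexan-2-yl)-2-methylocta-1,6-dien-3-one | COC(OC)CCCC(C)(C)[C@@H](/C=C/C)CC(=O)C(C)=C | intermediate
11 | (R)-4-(6,6-dimethoxy-2-methylhexan-2-yl)-2-methylcyclopent-2-en-1-one | COC(OC)CCCC(C)(C)[C@@H]1CC(=O)C(C)=C1 | intermediate
12 | cyclopent-3-en-1-ylmethanol | OCC1CC=CC1 | starting material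
13 | tert-butyl(cyclopent-3-en-1-ylmethoxy)dimethylsilane | CC(C)(C)[Si](C)(C)OCC1CC=CC1 | intermediate
14 | 3-(TBSO-methyl)pentanedial | O=CCC(CO[Si](C)(C)C(C)(C)C)CC=O | intermediate
15 | 3-(TBSO-methyl)pentanedioic acid | OC(=O)CC(CO[Si](C)(C)C(C)(C)C)CC(=O)O | intermediate
16 | 4-(TBSO-methyl)oxane-2,6-dione | O=C1CC(CO[Si](C)(C)C(C)(C)C)CC(=O)O1 | intermediate
17 | (R)-3-(TBSO-methyl)-5-methoxy-5-oxopentanoic acid | COC(=O)C[C@H](CO[Si](C)(C)C(C)(C)C)CC(=O)O | intermediate
18 | methyl (R)-3-(TBSO-methyl)-5-hydroxypentanoate | COC(=O)C[C@H](CO[Si](C)(C)C(C)(C)C)CCO | intermediate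
19 | (R)-4-(TBSO-methyl)oxan-2-one | O=C1C[C@H](CO[Si](C)(C)C(C)(C)C)CCO1 | intermediate
20 | (3R,4R)-4-(TBSO-methyl)-3-[(1R,4R)-4-(6,6-dimethoxy-2-methylhexan-2-yl)-1-hydroxy-2-methylcyclopent-2-en-1-yl]oxan-2-one | COC(OC)CCCC(C)(C)[C@@H]1C[C@@](O)([C@@H]2C(=O)OCC[C@H]2CO[Si](C)(C)C(C)(C)C)C(C)=C1 | intermediate
21 | (2S,3R)-3-(TBSO-methyl)-2-[(1R,4R)-4-(6,6-dimethoxy-2-methylhexan-2-yl)-1-hydroxy-2-methylcyclopent-2-en-1-yl]pentane-1,5-diol | COC(OC)CCCC(C)(C)[C@@H]1C[C@@](O)([C@H](CO)[C@H](CO[Si](C)(C)C(C)(C)C)CCO)C(C)=C1 | intermediate
22 | (2S,3R)-5-(TBSO)-3-(TBSO-methyl)-2-[(1R,4R)-4-(6,6-dimethoxy-2-methylhexan-2-yl)-1-hydroxy-2-methylcyclopent-2-en-1-yl]pentan-1-ol | COC(OC)CCCC(C)(C)[C@@H]1C[C@@](O)([C@H](CO)[C@H](CO[Si](C)(C)C(C)(C)C)CCO[Si](C)(C)C(C)(C)C)C(C)=C1 | intermediate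
23 | (2S,3R)-5-(TBSO)-3-(TBSO-methyl)-2-[(1R,4R)-4-(6,6-dimethoxy-2-methylhexan-2-yl)-1-hydroxy-2-methylcyclopent-2-en-1-yl]pentyl acetate | COC(OC)CCCC(C)(C)[C@@H]1C[C@@](O)([C@H](COC(C)=O)[C@H](CO[Si](C)(C)C(C)(C)C)CCO[Si](C)(C)C(C)(C)C)C(C)=C1 | intermediate
24 | (2S,3R)-5-(TBSO)-3-(TBSO-methyl)-2-[(1R,4R)-1-hydroxy-2-methyl-4-(2-methyl-6-oxohexan-2-yl)cyclopent-2-en-1-yl]pentyl acetate | O=CCCCC(C)(C)[C@@H]1C[C@@](O)([C@H](COC(C)=O)[C@H](CO[Si](C)(C)C(C)(C)C)CCO[Si](C)(C)C(C)(C)C)C(C)=C1 | intermediate
25 | (2R,3R)-5-(TBSO)-3-(TBSO-methyl)-2-[(1S,3aR,8R,8aR)-8-hydroxy-1,4,4-trimethyl-2-oxodecahydroazulen-1-yl]pentyl acetate | O[C@@H]1CCCC(C)(C)[C@@H]2CC(=O)[C@@](C)([C@H](COC(C)=O)[C@H](CO[Si](C)(C)C(C)(C)C)CCO[Si](C)(C)C(C)(C)C)[C@H]12 | intermediate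
26 | (2R,3R)-5-(TBSO)-3-(TBSO-methyl)-2-[(1S,3aR,8R,8aR)-1,4,4-trimethyl-2-oxo-8-(TESO)decahydroazulen-1-yl]pentyl acetate | CC[Si](CC)(CC)O[C@@H]1CCCC(C)(C)[C@@H]2CC(=O)[C@@](C)([C@H](COC(C)=O)[C@H](CO[Si](C)(C)C(C)(C)C)CCO[Si](C)(C)C(C)(C)C)[C@H]12 | intermediate
27 | (2R,3R)-5-(TBSO)-3-(TBSO-methyl)-2-[(1S,2R,3aR,8R,8aR)-2-hydroxy-1,4,4-trimethyl-8-(TESO)decahydroazulen-1-yl]pentyl acetate | CC[Si](CC)(CC)O[C@@H]1CCCC(C)(C)[C@@H]2C[C@@H](O)[C@@](C)([C@H](COC(C)=O)[C@H](CO[Si](C)(C)C(C)(C)C)CCO[Si](C)(C)C(C)(C)C)[C@H]12 | intermediate
28 | (2R,3R)-5-(TBSO)-3-(TBSO-methyl)-2-[(1S,2R,3aR,8R,8aR)-1,4,4-trimethyl-2-[(phenoxycarbonothioyl)oxy]-8-(TESO)decahydroazulen-1-yl]pentyl acetate | CC[Si](CC)(CC)O[C@@H]1CCCC(C)(C)[C@@H]2C[C@@H](OC(=S)Oc3ccccc3)[C@@](C)([C@H](COC(C)=O)[C@H](CO[Si](C)(C)C(C)(C)C)CCO[Si](C)(C)C(C)(C)C)[C@H]12 | intermediate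
29 | (2R,3R)-5-(TBSO)-3-(TBSO-methyl)-2-[(1S,3aR,8R,8aR)-1,4,4-trimethyl-8-(TESO)decahydroazulen-1-yl]pentyl acetate | CC[Si](CC)(CC)O[C@@H]1CCCC(C)(C)[C@@H]2CC[C@@](C)([C@H](COC(C)=O)[C@H](CO[Si](C)(C)C(C)(C)C)CCO[Si](C)(C)C(C)(C)C)[C@H]12 | intermediate
30 | (2R,3R)-5-hydroxy-2-[(1S,3aR,8R,8aR)-8-hydroxy-1,4,4-trimethyldecahydroazulen-1-yl]-3-(hydroxymethyl)pentyl acetate | O[C@@H]1CCCC(C)(C)[C@@H]2CC[C@@](C)([C@H](COC(C)=O)[C@H](CO)CCO)[C@H]12 | intermediate
31 | (2R)-2-[(1S,3aR,8R,8aR)-8-hydroxy-1,4,4-trimethyldecahydroazulen-1-yl]-2-[(3R)-5-hydroxyoxolan-3-yl]ethyl acetate (anomers) | O[C@@H]1CCCC(C)(C)[C@@H]2CC[C@@](C)([C@H](COC(C)=O)[C@@H]3COC(O)C3)[C@H]12 | intermediate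
32 | (2R)-2-[(1S,3aR,8R,8aR)-8-hydroxy-1,4,4-trimethyldecahydroazulen-1-yl]-2-[(3R)-5-oxooxolan-3-yl]ethyl acetate | O[C@@H]1CCCC(C)(C)[C@@H]2CC[C@@](C)([C@H](COC(C)=O)[C@@H]3COC(=O)C3)[C@H]12 | intermediate
33 | (2R)-2-[(3R)-5-oxooxolan-3-yl]-2-[(1S,3aR,8aR)-1,4,4-trimethyl-8-oxodecahydroazulen-1-yl]ethyl acetate | O=C1CCCC(C)(C)[C@@H]2CC[C@@](C)([C@H](COC(C)=O)[C@@H]3COC(=O)C3)[C@H]12 | intermediate
34 | (2R)-2-[(3R)-5-oxooxolan-3-yl]-2-[(1R,3aR,8aS)-1,4,4-trimethyl-8-methylidenedecahydroazulen-1-yl]ethyl acetate | C=C1CCCC(C)(C)[C@@H]2CC[C@@](C)([C@H](COC(C)=O)[C@@H]3COC(=O)C3)[C@H]12 | target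

## Step count and risks

Total step count: 26. Longest linear sequence: 21 steps (steps 1–7 and 13–26, from isobutyronitrile 1); the lactone branch (steps 8–12) adds 5 steps.

**Step 18 (key step).** The most likely failure is loss of a proton from the C8 methyl group before C14 shifts (an ene-type termination), helped by a slow seven-membered closure; ionisation of the tertiary allylic C7–O bond by the Lewis acid is the second concern. Fallback: the cascade is split in two, setting out from 24. The Me2AlCl-promoted carbonyl-ene cyclisation is allowed to run to the exocyclic-methylene diol, (2S,3R)-5-(TBSO)-3-(TBSO-methyl)-2-[(2R,3aR,8R,8aR)-2,8-dihydroxy-4,4-dimethyl-1-methylidenedecahydroazulen-2-yl]pentyl acetate F1, which already holds the C9–C10 bond and the cis fusion. A catalytic strong Brønsted acid (HNTf2, CH2Cl2, −78 to −40 °C) then protonates the methylidene group, regenerates the C8 cation next to the intact C7 carbinol and triggers the same suprafacial shift of C14 (acid-promoted semipinacol rearrangement), which returns to the route at 25.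

**Step 13.** Proton transfer from the enone to the basic lactone enolate, reversal of the addition on warming with drift toward conjugate addition, and incomplete facial discrimination at C7 are the likely problems. Fallback: the enolate is generated reductively instead of by deprotonation. Setting out from 19, LiN(iPr)2 followed by 1,2-dibromotetrachloroethane gives (4S)-3-bromo-4-(TBSO-methyl)oxan-2-one F3 (C3 epimers; C4 spatially as in 19). SmI2 in THF at −78 °C in the presence of 11 forms a non-basic samarium enolate that adds irreversibly to the ketone (samarium Reformatsky reaction), returning at 20.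

**Step 15.** Too small a rate difference between the two primary hydroxyls would give silylation at C15 or at both positions. Fallback: the C7 and C15 hydroxyls are tied together first. Setting out from 21, phenylboronic acid and MgSO4 in CH2Cl2 give the six-membered cyclic phenylboronate of the C7/C15 1,3-diol F4. Silylation (tBuMe2SiCl, imidazole) of the only free hydroxyl gives the C11 TBS ether of that boronate F5, and oxidative removal of boron (H2O2, aqueous NaHCO3, THF) returns at 22.

**Step 17.** Acid-promoted ionisation of the tertiary allylic alcohol (dehydration to a cyclopentadiene or allylic transposition) may compete with acetal hydrolysis. Fallback: the aldehyde is released without aqueous acid and the carbinol is protected in the same operation. Setting out from 23, Et3SiOTf and 2,4,6-collidine in CH2Cl2 at 0 °C, followed by water, give the tertiary silyl ether aldehyde, (2S,3R)-5-(TBSO)-3-(TBSO-methyl)-2-[(1R,4R)-2-methyl-4-(2-methyl-6-oxohexan-2-yl)-1-(TESO)cyclopent-2-en-1-yl]pentyl acetate F2. The cascade is then run on the silyl ether with SnCl4 in CH2Cl2 at −78 °C, the silyl group leaving as the chlorosilane, and the route is rejoined at 25.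

## Further compounds

F1 | step 18 | (2S,3R)-5-(TBSO)-3-(TBSO-methyl)-2-[(2R,3aR,8R,8aR)-2,8-dihydroxy-4,4-dimethyl-1-methylidenedecahydroazulen-2-yl]pentyl acetate | O[C@@H]1CCCC(C)(C)[C@@H]2C[C@@](O)([C@H](COC(C)=O)[C@H](CO[Si](C)(C)C(C)(C)C)CCO[Si](C)(C)C(C)(C)C)C(=C)[C@H]12
F2 | step 17 | (2S,3R)-5-(TBSO)-3-(TBSO-methyl)-2-[(1R,4R)-2-methyl-4-(2-methyl-6-oxohexan-2-yl)-1-(TESO)cyclopent-2-en-1-yl]pentyl acetate | O=CCCCC(C)(C)[C@@H]1C[C@@](O[Si](CC)(CC)CC)([C@H](COC(C)=O)[C@H](CO[Si](C)(C)C(C)(C)C)CCO[Si](C)(C)C(C)(C)C)C(C)=C1
F3 | step 13 | (4S)-3-bromo-4-(TBSO-methyl)oxan-2-one (C3 epimers) | O=C1OCC[C@@H](CO[Si](C)(C)C(C)(C)C)C1Br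
F4 | step 15 | cyclic phenylboronate of 21 across the C7 and C15 hydroxyls (2-phenyl-1,3,2-dioxaborinane spiro-fused at C7), C11 hydroxyl free | COC(OC)CCCC(C)(C)[C@@H]1C[C@]2(OB(c3ccccc3)OC[C@@H]2[C@H](CO[Si](C)(C)C(C)(C)C)CCO)C(C)=C1
F5 | step 15 | C11 tert-butyldimethylsilyl ether of the cyclic phenylboronate of 21 | COC(OC)CCCC(C)(C)[C@@H]1C[C@]2(OB(c3ccccc3)OC[C@@H]2[C@H](CO[Si](C)(C)C(C)(C)C)CCO[Si](C)(C)C(C)(C)C)C(C)=C1
A1 | alternative 1 | C12=C13 methylidene alcohol with free C16 hydroxyl and C10 ketone (hydroformylation substrate) | O=C1CCCC(C)(C)[C@@H]2CC[C@@](C)([C@H](COC(C)=O)C(=C)CO)[C@H]12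
A2 | alternative 1 | γ-lactol with C10 ketone (anomers), product of the hydroformylation | O=C1CCCC(C)(C)[C@@H]2CC[C@@](C)([C@H](COC(C)=O)[C@@H]3COC(O)C3)[C@H]12
A3 | alternative 2 | 1-vinylcyclopentene carrying the quaternary C8 with the complete side chain | C=CC1=CCC[C@@]1(C)[C@H](COC(C)=O)[C@@H]2COC(=O)C2
A4 | alternative 2 | 2-(trimethylsilyl)ethyl 2-diazo-4-methylpent-3-enoate | CC(C)=CC(=[N+]=[N-])C(=O)OCC[Si](C)(C)C
A5 | alternative 2 | bicyclic cycloheptadiene ester with C2 ester and C9=C10 alkene, product of cyclopropanation and Cope rearrangement | C[Si](C)(C)CCOC(=O)C1=CC(C)(C)[C@@H]2CC[C@@](C)([C@H](COC(C)=O)[C@@H]3COC(=O)C3)C2=CC1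
A6 | alternative 3 | tert-butyl cycloheptene-1-carboxylate with gem-dimethyl at C4 and the C5 chain ending in the C8 methylidene | CC(C)(C)OC(=O)C1=C[C@@H](CCC(=C)[C@H](COC(C)=O)[C@@H]2COC(=O)C2)C(C)(C)CCC1
A7 | alternative 3 | cis-hydroazulene C10 tert-butyl ester, product of the radical cyclisation | CC(C)(C)OC(=O)[C@H]1CCCC(C)(C)[C@@H]2CC[C@@](C)([C@H](COC(C)=O)[C@@H]3COC(=O)C3)[C@H]12
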